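## Structural features

Compound 28 is built from two five-membered rings joined by one single bond: ring A, a cyclopentane (C1–C5), and ring B, a cyclopent-2-enone (C1'–C5', C2' the carbonyl, C3'=C4'), linked through C5–C1'. Ring A carries at C1 a free tertiary hydroxyl and the acetoxymethyl carbon C6, at C4 the chain C7(CH3)=C8H–C9H2–C10H=C11(CH3)2 with a Z C7=C8 bond (ring A and C9 cis), and at C5 ring B. C6, C7 and C1' lie on one face of ring A and the C1 oxygen on the other. The five stereocentres form one unbroken array, C1–C5–C4 in ring A and C5–C1'–C5' across the inter-ring bond; on ring B the ring A substituent at C1' and the methyl at C5' are cis. The fragile points are C1' (α to the ketone and held in the less stable cis arrangement, so open to epimerisation by acid or base), the skipped 1,4-diene with its doubly allylic C9, and the primary acetate beside a free tertiary alcohol. The real difficulties are three: passing configuration from ring A across the rotating C5–C1' bond to C1' and C5', making the Z trisubstituted alkene at C7, and telling apart the two cis carbon arms on C4 and C5. The key step exploits the fact that these arms differ in length and oxidation level: C7 (one carbon, later sp2) on C4 and C1'–C2' (two carbons, C2' later the ketone) on C5. Joined through an oxygen between C7 and C2' they form a six-membered lactone cis-fused to ring A, and C1–C2–C3 with C6 can then be laid across the lactone alkene as one allenoate unit.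

## Logic of the disconnections

28 ⇒ 27 ⇒ 26 ⇒ 25. The ring B carbonyl is taken back to an allylic carbinol, the acetate to the free primary alcohol and the diol to its ketal. No skeletal bond is cut. The reason is that the ketone is what makes C1' epimerisable, so it is unveiled last and under neutral conditions. The gain is that every earlier step sees a robust cyclopentenol. The forward steps must acylate only the primary hydroxyl of 26 and oxidise only the allylic alcohol of 27.

25 ⇒ 24. The C3'=C4' bond is cut. Ring B becomes an open 1,6-diene with two terminal vinyl groups. The ring-closing catalyst must leave the two trisubstituted chain alkenes alone.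

24 ⇒ 23 ⇒ 22. The C2'–C3' bond is cut, leaving an aldehyde at C2' and a vinyl nucleophile, and the aldehyde is traced to the primary alcohol. C3' then comes from a commodity reagent. The addition must not deprotonate C1'; the new carbinol centre is irrelevant because it is oxidised later.

22 ⇒ 19 + 20. The C9–C10 bond between an allylic sp3 carbon and a vinylic carbon is cut. This makes the chain terminus a separate four-carbon piece. The coupling must take place at C9 and not at C7, and must leave the Z geometry alone.

19 ⇒ 18 ⇒ 17 ⇒ 16. The C7–CH3 bond is cut and C9 is returned to the ester level. The Z alkene then follows from syn addition of methyl and hydrogen across a C7≡C8 triple bond, the most reliable source of this geometry. The adduct must be protonated cold so that it cannot equilibrate. The carbonate on the C2' oxygen needs no step of its own, because the hydride that reduces the ester also removes it.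

16 ⇒ 14. The C8–C9 bond is cut, leaving a C4 alkynyl group and a one-carbon acylating agent. The same reagent caps the C2' hydroxyl.

14 ⇒ 11. The C1'–C5' bond is cut with allylic transposition, and C2' is returned to the ester level. Both ring B stereocentres then derive from a (E)-butenyl ester through a chair transition state. The cut is placed here because C4 still carries a slim alkyne, which leaves one face of the enolate open. The step needs an E(O) enolate and face selection by ring A.

11 ⇒ 10 ⇒ 8. The ester C–O bond is cut and the acid traced to the arm alcohol. These are functional-group changes only; they need an oxidant that spares the alkyne and the ketal.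

8 ⇒ 7 ⇒ 6. The ketal is removed and the C2–H bond replaced by the C2–O bond of an oxirane. The tertiary carbinol then comes from an alkene. The hydride must attack C2 and not C1.

6 ⇒ 5. The C7≡C8 bond is cut, returning C7 to a masked aldehyde. The homologation must not epimerise C4.

5 ⇒ 4 ⇒ 3. The oxirane is traced to the C1=C2 alkene and both carbonyls are restored. Reducing the lactone only to the lactol keeps C7 at the aldehyde level and C2' at the alcohol level, so the two arms stay differentiated. The epoxidation must occur on the convex face.

3 ⇒ 1 + 2. The C1–C5 and C3–C4 bonds are cut. Ring A falls apart into two commercial compounds, and C4 and C5 are created cis in one operation. The annulation must be regioselective (α-attack) and enantioselective on a weak acceptor.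

## Other disconnections considered

Alternative 1: The cut is the C4–C5 bond of ring A, with a temporary O–C1' bond. In the forward sense the open-chain dialdehyde A1 (C1/C6 diol already present as its acetonide) condenses with N-methylaniline A2 at the C1' aldehyde. The enamine adds through C5 to the enal β-carbon C4, and the enal oxygen closes onto C1' to give the cis-fused dihydropyran aminal A3.
- In its favour: one operation makes ring A and the cis C4/C5 pair from an open chain. The reaction is intramolecular, which is better than a bimolecular annulation on a weak acceptor. C1 oxygenation and C6 are present from the start, so the epoxidation and hydride steps of the chosen plan are not needed; this is also better. C7 arrives with its methyl and with C7=C8 locked in a ring in which C4 and the C8 oxygen are cis, the same relation the target needs between C4 and C9. A stereoretentive exchange of that C8–O bond for C8–C9 would give the Z alkene without an alkyne detour, which is potentially better.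
- Against it: the ring fusion only guarantees cis C4/C5. Their relation to the quaternary C1 rests on 1,2-induction in a flexible transition state, whereas the chosen plan places the C1 oxygen afterwards on a rigid bicycle. A1 needs its own enantioselective synthesis of a quaternary carbinol. C1' emerges at the aldehyde level without C2', so ring B would need two new C–C bonds at C1' and four carbons, against one C–C bond at C1' in the chosen plan.
- Comparison: both are nucleophile-triggered Michael-type closures (amine here, phosphine in the chosen plan), so they are equal in kind. Alternative 1 is shorter for ring A and C7 and longer for ring B, with no clear net gain.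

Alternative 2: The cut is the C1–C2 bond. In the forward sense a chiral secondary amine converts one enantiotopic aldehyde of the meso-dialdehyde A4 into its enamine, which adds to the other aldehyde; loss of water gives the cyclopentene carbaldehyde A5.
- In its favour: A4 is achiral and would be quick to make from symmetric material. The closure is intramolecular and organocatalytic, which is better on reactivity. The C6 formyl group on C1=C2 of A5 is set up for the same reduction, epoxidation and hydride opening as the chosen plan, so the two are equal on C1.
- Against it: the C4 and C5 arms of A5 are the same protected hydroxymethyl group and differ only in position. Telling C7 from C1' would cost extra steps, whereas 3 holds them at different chain lengths and oxidation levels from the outset. The C5 arm has one carbon, so C2' must still be added. The enantioselection depends on distinguishing two aldehydes whose stereocentres are β to the reacting carbons.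
- Comparison: the key step is as short as step 1 and is equal on step count there. The route as a whole would be longer because of the arm differentiation.

Alternative 3: The cut is three bonds of ring B (C1'–C2', C2'–C3', C4'–C5'). In the forward sense the C5 ethynyl compound A6, with ring A and the chain complete, is combined under cobalt mediation with ethylene A8 and carbon monoxide A9 to give the 2-substituted cyclopent-2-enone A7.
- In its favour: ring B is assembled in one late step. Only the C5' methyl and the C3'=C4' unsaturation would remain, about four operations against seven for ring B in the chosen plan, so it is better on step count for ring B. C1' is sp2 in A7, so the cis relation could be set by methyl conjugate addition followed by kinetic protonation anti to the methyl.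
- Against it: A6 needs an ethynyl group directly on C5, which 3 does not supply (C5 carries two carbons there), so ring A would need a different synthesis. The alkyne is flanked by two cis substituents and ethylene is a reluctant partner. C5' would be set by 1,3-induction from ring A and C1' in a separate protonation, two events where the chosen plan ties C1' and C5' together in one chair transition state. Both plans depend on ring A for the absolute sense, so they are equal on that point. The final desaturation needs enolisation away from C1'.
- Comparison: this step solves ring B and says nothing about ring A. It is complementary to the chosen annulation rather than a replacement for it.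

Key step: step 1

Assumption: the (S)-phosphepine named in step 1 is taken to give 3 as drawn; if its sense of induction is the opposite, the (R)-catalyst is used and nothing else changes.

## Steps

Step 1
Reactants: 1 ethyl buta-2,3-dienoate; 2 5,6-dihydro-2H-pyran-2-one
Product: 3 ethyl (4aR,7aR)-1-oxo-1,3,4,4a,7,7a-hexahydrocyclopenta[c]pyran-5-carboxylate (cis-fused cyclopentene δ-lactone; ring A with C1=C2 and the ester on C1)
Conditions: (S)-4-tert-butyl-4,5-dihydro-3H-dinaphtho[2,1-c:1',2'-e]phosphepine (10 mol %), toluene, 23 °C, 1 (1.5 equiv) added over 8 h
Reagents that add atoms: none
Why: This is a phosphine-catalysed allenoate–alkene (3+2) annulation (Lu type), established for enones and other electron-poor alkenes and enantioselective with C2-symmetric phosphepines; a plain unsaturated δ-lactone is a weak member of that acceptor class. The phosphine adds to the central carbon of 1 to give a phosphonium dienolate; its α-carbon (future C1) adds to the β-carbon of 2 (C5), the lactone enolate carbon (C4) then attacks the vinylphosphonium terminus (C3), and proton transfer with loss of the phosphine leaves the C1=C2 enoate. Ring A is the only ring closed, by a Michael addition followed by an intramolecular, formally 5-endo-trig, Michael-type closure. C4 and C5 must emerge cis because the acceptor alkene is held Z in the six-membered ring and a trans-fused bicycle of this size is out of reach. The absolute configuration is set at C5 in the first C–C bond formation, where the chiral phosphonium group shields one face of the dienolate; C4 follows from the ring fusion. The step needs α- rather than γ-attack of the dienolate, which this catalyst class favours for the unsubstituted allenoate with β-substituted acceptors, and it needs annulation to outrun self-condensation of 1, which the slow addition of 1 serves.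

Step 2
Reactants: 3
Product: 4 (4aR,7aR)-5-(hydroxymethyl)-1,3,4,4a,7,7a-hexahydrocyclopenta[c]pyran-1-ol (lactol, both anomers; allylic alcohol at C6)
Conditions: i-Bu2AlH (3.3 equiv), CH2Cl2, −78 °C; aq. KNaC4H4O6
Reagents that add atoms: none
Why: Aluminium hydride reduction takes the lactone only to the lactol (stable tetrahedral aluminate at −78 °C) and the conjugated ester fully to the allylic alcohol. C7 therefore stays at the aldehyde level and C2' at the alcohol level; no stereocentre is touched.

Step 3
Reactants: 4
Product: 5 C1–C2 epoxide of 4 (oxirane at positions 5,6 of the bicycle), oxygen on the face opposite the pyran ring; lactol as anomer mixture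
Conditions: mCPBA, NaHCO3, CH2Cl2, 0 °C
Reagents that add atoms: 3-chloroperbenzoic acid, OOC(=O)c1cccc(Cl)c1
Why: Prilezhaev epoxidation of the trisubstituted allylic alcohol. The cis-fused bicycle leaves only the convex face of C1=C2 open (the C5–C1' bond covers the other), so the C1 oxygen ends trans to both carbon arms as the target requires. The bicarbonate buffer keeps the lactol hydroxyl from opening the oxirane under acid.

Step 4
Reactants: 5
Product: 6 [1,2-epoxy-4-ethynyl-5-(2-hydroxyethyl)cyclopentyl]methanol; ethynyl (C4), hydroxyethyl (C5) and CH2OH (C1) mutually cis, oxirane oxygen trans to them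
Conditions: dimethyl (1-diazo-2-oxopropyl)phosphonate, K2CO3, MeOH, 0 → 23 °C
Reagents that add atoms: dimethyl (1-diazo-2-oxopropyl)phosphonate, COP(=O)(OC)C(=[N+]=[N-])C(C)=O
Why: Ohira–Bestmann (Seyferth–Gilbert) homologation acts on the open hydroxy-aldehyde form of the lactol. C7 becomes the alkyne carbon on C4 and the C2' hydroxyl is released; C4 stays cis as long as alkynylation outruns enolisation of the aldehyde.

Step 5
Reactants: 6
Product: 7 4-ethynyl-5-(2-hydroxyethyl)-1-(hydroxymethyl)cyclopentan-1-ol (ring A locants as in 28; C1 hydroxyl trans to the cis C4 and C5 substituents)
Conditions: LiBHEt3 (4 equiv), THF, 0 → 23 °C; aq. NH4Cl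
Reagents that add atoms: none
Why: Hydride opens the trisubstituted epoxide by SN2 attack at the secondary carbon C2 (the usual regiochemistry of this borohydride), which leaves the C1–O bond and its configuration intact and gives the tertiary alcohol. The reagent is fast enough to outrun participation by the arm alkoxide, and the alkyne is inert.

Step 6
Reactants: 7
Product: 8 acetonide of the C1/C6 diol of 7 (2,2-dimethyl-1,3-dioxolane spiro-fused at C1); 2-hydroxyethyl arm free
Conditions: Me2C(OMe)2, PPTS (cat.), acetone, 23 °C
Reagents that add atoms: 2,2-dimethoxypropane, COC(C)(C)OC
Why: Acid-catalysed ketalisation. Only the 1,2-diol (tertiary C1–OH, primary C6–OH) can close a five-membered dioxolane, so the arm alcohol stays free.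

Step 7
Reactants: 8
Product: 10 arm carboxylic acid (C2' = CO2H) of 8, via arm aldehyde 9 (not isolated)
Conditions: TEMPO (0.2 equiv), PhI(OAc)2 (2.5 equiv), MeCN–H2O (1:1), 23 °C
Reagents that add atoms: water, O
Why: Oxoammonium oxidation (TEMPO with PhI(OAc)2) takes the primary alcohol through the aldehyde hydrate to the acid. Alkyne and ketal are untouched and no stereocentre is α to the new carbonyl.

Step 8
Reactants: 10
Product: 11 (E)-but-2-en-1-yl ester of 10
Conditions: (E)-but-2-en-1-ol, EDC·HCl, DMAP, CH2Cl2, 0 → 23 °C
Reagents that add atoms: (E)-but-2-en-1-ol, C/C=C/CO
Why: Steglich-type carbodiimide esterification. The butenyl unit carries the future C5', its methyl and C4'.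

Step 9
Reactants: 11
Product: 14 primary alcohol bearing C1' and C5' (C2' = CH2OH; C4 trimethylsilylethynyl), via silyl ketene acetal 12 (not isolated), via trimethylsilyl ester 13 (not isolated)
Conditions: LiN(i-Pr)2 (2.3 equiv), THF, −78 °C; Me3SiCl (4 equiv), −78 → 45 °C; volatiles removed; LiAlH4, Et2O, 0 °C
Reagents that add atoms: chlorotrimethylsilane, C[Si](C)(C)Cl
Why: Ireland–Claisen rearrangement followed by hydride reduction of the silyl ester in the same flask; the extra equivalent of base turns the terminal alkyne into its C-silyl derivative. Kinetic enolisation in THF gives the E(O) ketene acetal (C5 cis to the allylic oxygen), and the chair transition state with the (E)-butenyl unit gives the C1'/C5' relation that becomes cis on ring B. With C5–H eclipsing the ketene acetal (allylic strain), the butenyl unit should bond on the face flanked by the rod-like alkynyl group on C4 and away from the C6 methylene on quaternary C1, which is the face that gives the required C1' configuration.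

Step 10
Reactants: 14
Product: 16 methyl ynoate methyl carbonate (C4–C≡C–CO2Me; C2'–OCO2Me), via dilithium alkoxide acetylide 15 (not isolated)
Conditions: MeLi (2.5 equiv), THF, 0 → 23 °C; ClCO2Me (3 equiv), −78 → 0 °C
Reagents that add atoms: methyl chloroformate, COC(Cl)=O
Why: MeLi deprotonates the alcohol and cleaves the alkynyl–silicon bond to the lithium acetylide, and both anions are then acylated. C9 arrives as the ester carbon and the C2' hydroxyl is masked as a carbonate without a separate protection step.

Step 11
Reactants: 16
Product: 17 methyl (Z)-3-methyl enoate (C4–C(CH3)=CH–CO2Me, ring A and ester cis), carbonate retained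
Conditions: Me2CuLi (from CuI and MeLi, 2 equiv), THF, −78 °C; MeOH, −78 °C; aq. NH4Cl
Reagents that add atoms: lithium dimethylcuprate, [Li+].C[Cu-]C
Why: Syn carbocupration (conjugate addition) of the alkynoate puts methyl on C7 and copper on C8 on the same side. Protonation with retention at −78 °C places H cis to the methyl, so ring A and C9 are cis (Z). The saturated carbonate and the vinyl group do not react with the cuprate at this temperature.

Step 12
Reactants: 17
Product: 18 diol: (Z)-allylic alcohol at C9 and primary alcohol at C2'
Conditions: i-Bu2AlH (6 equiv), CH2Cl2, −78 → 0 °C; aq. KNaC4H4O6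
Reagents that add atoms: none
Why: 1,2-Reduction of the enoate to the allylic alcohol leaves the Z geometry unchanged. The same hydride cleaves the carbonate and returns the C2' alcohol.

Step 13
Reactants: 18
Product: 19 (Z)-allylic chloride at C9, C2' alcohol free
Conditions: N-chlorosuccinimide (2.2 equiv), Me2S, CH2Cl2, −20 → 0 °C
Reagents that add atoms: N-chlorosuccinimide, ClN1C(=O)CCC1=O
Why: Corey–Kim halogenation: chloride displaces the alkoxysulfonium salt of the allylic alcohol at the primary carbon without allylic shift or change of geometry. The salt of the saturated primary alcohol is not displaced and returns the alcohol on aqueous work-up.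

Step 14
Reactants: 19; 20 1-bromo-2-methylprop-1-ene
Product: 22 alcohol with the complete Z chain C7–C11 (C2' = CH2OH), via (2-methylprop-1-enyl)magnesium bromide 21 (not isolated)
Conditions: 20, Mg, THF, 45 °C (3 equiv of 21); CuI (10 mol %), then 19, THF, −30 → 0 °C
Reagents that add atoms: none
Why: Copper-catalysed coupling of an alkenyl Grignard reagent with a primary allylic chloride. Attack at C9 is preferred because the alternative carbon C7 is fully substituted and crowded, and the C7=C8 geometry is not involved; one equivalent of 21 is spent on the free hydroxyl.

Step 15
Reactants: 22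
Product: 23 aldehyde (C2' = CHO)
Conditions: Dess–Martin periodinane, NaHCO3, CH2Cl2, 0 → 23 °C
Reagents that add atoms: none
Why: Dess–Martin oxidation of the single primary alcohol under buffered, non-enolising conditions, so C1' (now α to a carbonyl) keeps its configuration.

Step 16
Reactants: 23
Product: 24 allylic alcohol C2'H(OH)–CH=CH2 (both C2' epimers) beside the C5' vinyl group
Conditions: CH2=CHMgBr, CeCl3, THF, −78 °C
Reagents that add atoms: vinylmagnesium bromide, C=C[Mg]Br
Why: 1,2-Addition of a vinylcerium reagent (Imamoto conditions), chosen because it adds to hindered, enolisable aldehydes without deprotonating C1'. The C2' carbinol centre need not be controlled since it is oxidised in step 20.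

Step 17
Reactants: 24
Product: 25 cyclopent-2-en-1-ol form of ring B (cis 4-methyl and 5-ring A substituents, both C2' epimers), acetonide retained
Conditions: RuCl2(=CHPh)(PCy3)2 (first-generation Grubbs catalyst, 5 mol %), CH2Cl2, 40 °C
Reagents that add atoms: none
Why: Ring-closing metathesis of the two monosubstituted vinyl groups forms C3'=C4' and closes ring B with loss of ethene. The first-generation catalyst does not engage the trisubstituted chain alkenes, and the C1'/C5' relation is carried over unchanged.

Step 18
Reactants: 25
Product: 26 triol (C1–OH, C6–OH, C2'–OH)
Conditions: AcOH–H2O–THF (3:1:1), 40 °C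
Reagents that add atoms: none
Why: Mild hydrolysis of the dioxolane while ring B is still a cyclopentenol, so no epimerisable centre is exposed to acid.

Step 19
Reactants: 26
Product: 27 C6 acetate of 26 (tertiary C1–OH and ring B carbinol free)
Conditions: AcCl (1.1 equiv), 2,4,6-collidine, CH2Cl2, −78 °C
Reagents that add atoms: acetyl chloride, CC(Cl)=O
Why: Low-temperature acylation with acetyl chloride and collidine is selective for primary over secondary hydroxyls. The tertiary C1 hydroxyl and the hindered ring B carbinol should stay free.

Step 20
Reactants: 27
Product: 28 [(1R,2S,3R)-1-hydroxy-3-[(2Z)-6-methylhepta-2,5-dien-2-yl]-2-[(1S,5R)-5-methyl-2-oxocyclopent-3-en-1-yl]cyclopentyl]methyl acetate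
Conditions: MnO2 (activated, excess), CH2Cl2, 23 °C
Reagents that add atoms: none
Why: Allylic alcohol oxidation on MnO2 is neutral and selective for the cyclopentenol. Both C2' epimers converge on the enone, and C1' becomes α to a ketone only in this last step, without contact with acid or base.

## Compound list

1 | ethyl buta-2,3-dienoate | CCOC(=O)C=C=C | starting material
2 | 5,6-dihydro-2H-pyran-2-one | O=C1C=CCCO1 | starting material
3 | ethyl (4aR,7aR)-1-oxo-1,3,4,4a,7,7a-hexahydrocyclopenta[c]pyran-5-carboxylate | CCOC(=O)C1=CC[C@H]2C(=O)OCC[C@@H]12 | intermediate
4 | (4aR,7aR)-5-(hydroxymethyl)-1,3,4,4a,7,7a-hexahydrocyclopenta[c]pyran-1-ol (anomer mixture) | OCC1=CC[C@H]2C(O)OCC[C@@H]12 | intermediate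
5 | C1–C2 epoxide of 4, oxirane oxygen trans to the pyran ring (anomer mixture) | OC[C@@]1(O2)[C@H]2C[C@H]3C(O)OCC[C@@H]13 | intermediate
6 | [1,2-epoxy-4-ethynyl-5-(2-hydroxyethyl)cyclopentyl]methanol, carbon substituents all cis, oxirane oxygen trans | OC[C@@]1(O2)[C@H]2C[C@@H](C#C)[C@H]1CCO | intermediate
7 | 4-ethynyl-5-(2-hydroxyethyl)-1-(hydroxymethyl)cyclopentan-1-ol, ring A configured as in 28 | OC[C@@]1(O)CC[C@@H](C#C)[C@H]1CCO | intermediate
8 | C1/C6 acetonide of 7, arm alcohol free | CC1(C)OC[C@@]2(O1)CC[C@@H](C#C)[C@H]2CCO | intermediate
9 | arm aldehyde of 8 (C2' = CHO) | CC1(C)OC[C@@]2(O1)CC[C@@H](C#C)[C@H]2CC=O | intermediate (not isolated)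
10 | arm carboxylic acid of 8 (C2' = CO2H) | CC1(C)OC[C@@]2(O1)CC[C@@H](C#C)[C@H]2CC(=O)O | intermediate
11 | (E)-but-2-en-1-yl ester of 10 | CC1(C)OC[C@@]2(O1)CC[C@@H](C#C)[C@H]2CC(=O)OC/C=C/C | intermediate
12 | (E)-O-trimethylsilyl ketene acetal of 11 (C5 cis to the butenyloxy group), alkyne C-silylated | CC1(C)OC[C@@]2(O1)CC[C@@H](C#C[Si](C)(C)C)[C@H]2/C=C(\OC/C=C/C)O[Si](C)(C)C | intermediate (not isolated)
13 | trimethylsilyl ester of the rearranged acid, C1' and C5' as in 28, alkyne C-silylated | CC1(C)OC[C@@]2(O1)CC[C@@H](C#C[Si](C)(C)C)[C@H]2[C@@H](C(=O)O[Si](C)(C)C)[C@H](C)C=C | intermediate (not isolated)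
14 | primary alcohol from 13 (C2' = CH2OH), C4 trimethylsilylethynyl | CC1(C)OC[C@@]2(O1)CC[C@@H](C#C[Si](C)(C)C)[C@H]2[C@@H](CO)[C@H](C)C=C | intermediate
15 | dilithium alkoxide acetylide from 14 | CC1(C)OC[C@@]2(O1)CC[C@@H](C#[C-])[C@H]2[C@@H](C[O-])[C@H](C)C=C.[Li+].[Li+] | intermediate (not isolated)
16 | methyl ynoate (C4–C≡C–CO2Me) with C2'–O methyl carbonate | CC1(C)OC[C@@]2(O1)CC[C@@H](C#CC(=O)OC)[C@H]2[C@@H](COC(=O)OC)[C@H](C)C=C | intermediate
17 | methyl (Z)-3-methyl enoate, carbonate retained | CC1(C)OC[C@@]2(O1)CC[C@@H](/C(C)=C\C(=O)OC)[C@H]2[C@@H](COC(=O)OC)[C@H](C)C=C | intermediate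
18 | diol: (Z)-allylic alcohol at C9, primary alcohol at C2' | CC1(C)OC[C@@]2(O1)CC[C@@H](/C(C)=C\CO)[C@H]2[C@@H](CO)[C@H](C)C=C | intermediate
19 | (Z)-allylic chloride at C9, C2' alcohol free | CC1(C)OC[C@@]2(O1)CC[C@@H](/C(C)=C\CCl)[C@H]2[C@@H](CO)[C@H](C)C=C | intermediate
20 | 1-bromo-2-methylprop-1-ene | CC(C)=CBr | starting material
21 | (2-methylprop-1-enyl)magnesium bromide | CC(C)=C[Mg]Br | intermediate (not isolated)
22 | alcohol with the complete (Z)-C7–C11 chain, C2' = CH2OH | CC1(C)OC[C@@]2(O1)CC[C@@H](/C(C)=C\CC=C(C)C)[C@H]2[C@@H](CO)[C@H](C)C=C | intermediate
23 | aldehyde, C2' = CHO | CC1(C)OC[C@@]2(O1)CC[C@@H](/C(C)=C\CC=C(C)C)[C@H]2[C@@H](C=O)[C@H](C)C=C | intermediate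
24 | allylic alcohol C2'H(OH)–CH=CH2 (C2' epimers) | CC1(C)OC[C@@]2(O1)CC[C@@H](/C(C)=C\CC=C(C)C)[C@H]2[C@@H](C(O)C=C)[C@H](C)C=C | intermediate
25 | ring B cyclopent-2-en-1-ol (C2' epimers), acetonide retained | CC1(C)OC[C@@]2(O1)CC[C@@H](/C(C)=C\CC=C(C)C)[C@H]2[C@H]1C(O)C=C[C@H]1C | intermediate
26 | triol (C1–OH, C6–OH, C2'–OH) | OC[C@@]1(O)CC[C@@H](/C(C)=C\CC=C(C)C)[C@H]1[C@H]1C(O)C=C[C@H]1C | intermediate
27 | C6 acetate of 26 | CC(=O)OC[C@@]1(O)CC[C@@H](/C(C)=C\CC=C(C)C)[C@H]1[C@H]1C(O)C=C[C@H]1C | intermediate
28 | [(1R,2S,3R)-1-hydroxy-3-[(2Z)-6-methylhepta-2,5-dien-2-yl]-2-[(1S,5R)-5-methyl-2-oxocyclopent-3-en-1-yl]cyclopentyl]methyl acetate | CC(=O)OC[C@@]1(O)CC[C@@H](/C(C)=C\CC=C(C)C)[C@H]1[C@H]1C(=O)C=C[C@H]1C | target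

## Step count and least certain steps

Total step count: 20. Longest linear sequence: 20 steps (1 and 2 to 28); 20 enters in step 14 through 21, which is made in the same flask.

**Step 1 (key step).** The β-substituted lactone is a weak acceptor. The likely failure is that the first Michael addition is too slow, so the dienolate is consumed by oligomerisation of 1; a bulky chiral phosphine makes this worse and may also give poor enantio- or α/γ-selectivity. The fallback sets out from 1 and 2 and returns at 3. The annulation is run with the small, strongly nucleophilic PBu3 (toluene, 60 °C, slow addition of 1), which should give the racemic cis-fused lactone ester F1. The enantiomers are separated by preparative chromatography on a chiral stationary phase; 3 goes forward and its mirror image, the (4aS,7aS)-lactone ester F2, is set aside. Enantiocontrol is thus moved from the catalyst to a separation.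

**Step 9.** The ketene acetal sits between two cis substituents on C1 and C4. The likely failure is poor facial selection, because the preference for the alkynyl-flanked face rests on a steric model of a flexible system; a slow rearrangement that lets the enolate decompose is also possible. The fallback sets out from 11 and returns at 16, and replaces substrate control by reagent control. Ester 11 is enolised with a chiral bromoborane, (R,R)- or (S,S)-2-bromo-4,5-diphenyl-1,3-bis(4-methylphenylsulfonyl)-1,3,2-diazaborolidine, and Et3N in toluene–hexane at −78 °C, and left to rearrange at −20 °C (enantiomer-selecting enolate Claisen rearrangement of allylic esters). Hydrolysis should give the ethynyl acid F3 (no C-silylation in this variant) and LiAlH4 the ethynyl alcohol F4. Treatment with n-BuLi (2.1 equiv) and then ClCO2Me joins the route at 16.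

**Step 4.** The aldehyde released from the lactol has its α-carbon C4 cis to the C5 arm. The likely failure is enolisation in K2CO3–MeOH leading to the trans isomer before the diazophosphonate anion has added, or slow opening of the lactol. The fallback sets out from 5 and returns at 6 and avoids base during the olefination. Lactol 5 is treated with Ph3P=CBr2, pre-formed from [Ph3PCHBr2]Br and KOt-Bu so that neither free base nor a bromophosphonium salt is present, to give the 1,1-dibromoalkene F5. Excess n-BuLi (THF, −78 °C) converts it into 6 by elimination and 1,2-shift (Corey–Fuchs sequence).

**Step 14.** The likely failures are ionisation of the allylic chloride with loss of Z geometry, partial attack at C7, or slow coupling of the hindered alkenyl Grignard reagent in the presence of the magnesium alkoxide. The fallback sets out from 19 and 20 and returns at 22 by a palladium-catalysed cross-coupling in place of the copper-mediated substitution. Reagent 21 is quenched with Bu3SnCl to give tributyl(2-methylprop-1-enyl)stannane F6, which is coupled with 19 under Stille conditions (Pd2(dba)3, AsPh3, THF, 50 °C); these tolerate the free hydroxyl.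

**Step 19.** The C6 hydroxyl is primary but neopentyl-like. The likely failure is incomplete discrimination from the ring B carbinol, giving over-acylation. The fallback sets out from 26 and returns at 28 by reversing the order of the last two operations. MnO2 first oxidises only the allylic carbinol to the enone diol F7, in which the primary hydroxyl is the only one that can be acylated, and Ac2O–pyridine at 0 °C then gives 28. The price is a short contact of the epimerisable enone with pyridine.

## Further compounds

F1 | step 1 | racemic cis-fused lactone ester (racemate of 3) | CCOC(=O)C1=CCC2C(=O)OCCC12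
F2 | step 1 | ethyl (4aS,7aS)-1-oxo-1,3,4,4a,7,7a-hexahydrocyclopenta[c]pyran-5-carboxylate (enantiomer of 3) | CCOC(=O)C1=CC[C@@H]2C(=O)OCC[C@H]12
F3 | step 9 | rearranged acid with free ethynyl group (C2' = CO2H; C1' and C5' as in 28) | CC1(C)OC[C@@]2(O1)CC[C@@H](C#C)[C@H]2[C@@H](C(O)=O)[C@H](C)C=C
F4 | step 9 | corresponding primary alcohol with free ethynyl group | CC1(C)OC[C@@]2(O1)CC[C@@H](C#C)[C@H]2[C@@H](CO)[C@H](C)C=C
F5 | step 4 | [4-(2,2-dibromoethenyl)-1,2-epoxy-5-(2-hydroxyethyl)cyclopentyl]methanol, configured as 6 | OC[C@@]1(O2)[C@H]2C[C@@H](C=C(Br)Br)[C@H]1CCO
F6 | step 14 | tributyl(2-methylprop-1-enyl)stannane | CC(C)=C[Sn](CCCC)(CCCC)CCCC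
F7 | step 19 | enone diol (deacetyl 28) | OC[C@@]1(O)CC[C@@H](/C(C)=C\CC=C(C)C)[C@H]1[C@H]1C(=O)C=C[C@H]1C
A1 | alternative 1 | open-chain dialdehyde: C1/C6 acetonide carrying the CH2–CHO branch (C5–C1') and the (E)-CH2CH2–CH=C(CH3)–CHO branch (C2–C3–C4=C7–C8) | CC1(C)OC[C@](CC=O)(CC/C=C(\C)C=O)O1
A2 | alternative 1 | N-methylaniline | CNc1ccccc1
A3 | alternative 1 | cis-fused N-methylanilino dihydropyran aminal of ring A (one C1' epimer) | CC1(C)OC[C@@]2(O1)CC[C@@H](C(C)=CO[C@@H]3N(C)c4ccccc4)[C@H]23
A4 | alternative 2 | meso-3,4-bis[(4-methoxybenzyloxy)methyl]hexanedial | O=CC[C@@H](COCc1ccc(OC)cc1)[C@@H](COCc1ccc(OC)cc1)CC=O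
A5 | alternative 2 | cis-4,5-bis[(4-methoxybenzyloxy)methyl]cyclopent-1-ene-1-carbaldehyde, single enantiomer | O=CC1=CC[C@@H](COCc2ccc(OC)cc2)[C@H]1COCc1ccc(OC)cc1
A6 | alternative 3 | C5 ethynyl ring A with the complete Z chain, C1/C6 acetonide | CC1(C)OC[C@@]2(O1)CC[C@@H](/C(C)=C\CC=C(C)C)[C@H]2C#C
A7 | alternative 3 | 2-(ring A)-cyclopent-2-enone, acetonide-protected | CC1(C)OC[C@@]2(O1)CC[C@@H](/C(C)=C\CC=C(C)C)[C@H]2C1=CCCC1=O
A8 | alternative 3 | ethylene | C=C
A9 | alternative 3 | carbon monoxide | [C-]#[O+]
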